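# Proposed synthesis of CNP0169816.1 by a two-directional epoxonium–allylsilane cascade

Locants follow the C30 squalene chain: left oxepane O/C2–C7, left cyclohexane C6–C11, bridge C12–C13, right cyclohexane C14–C19, right oxepane C18–C23/O. Stereodescriptors are CIP and were rederived for every structure.

## The problem

Target 21 consists of two trans-fused oxepane–cyclohexane bicycles joined through C11 and C14 by the C12–C13 ethylene bridge. It has ten stereocentres. Eight of them (C3, C6, C7, C11 and C22, C19, C18, C14, all S) form a C2-symmetric set, with a quaternary angular-methyl carbon (C6, C19) in each half.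

The symmetry is broken twice. C10 is R (acetate axial, syn to the C6 methyl), whereas C15 is S (acetate equatorial, its methyl syn-axial to the C19 methyl). C3 is acetylated, whereas C22 keeps a free hydroxyl; the half with the axial tertiary acetate is the one with the secondary acetate.

Inside one bicycle, stereocontrol is available. A trans-epoxide fixes C6/C7, a chair fixes C11, and the axial angular methyl biases additions at C10 or C15. Nothing relays information across the bridge, and nothing relays it from C3/C22 to C10/C15 of the same half, which lie seven bonds apart.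

The two tertiary acetates are hard to install and ionise under strong acid. The tertiary ethers at C2 and C23, and any polyepoxide or allylsilane precursor, do not tolerate Brønsted acid.

The feature that makes the key step possible is the atom pattern of each bicycle. The ring oxygen bridges tertiary C2 and secondary C7, C3 carries a hydroxyl, and quaternary C6 is bonded to C11. This is what remains when a 2,3-epoxide is opened at C2 by the oxygen of a 6,7-epoxide and that epoxide is opened at C6 by C11 of a C10=C11 alkene. All four rings therefore map onto one linear chain carrying four epoxides and two nucleophilic alkenes.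

## Retrosynthesis

**21 ⇒ 20 ⇒ 19 (acetyl C–O bonds, Si–O at C22).** The C3 and C22 hydroxyls are chemically equivalent, so three of four hydroxyls cannot be acetylated selectively. The free C22 hydroxyl is therefore masked as a silyl ether in 20, and the three acetates come from triol 19 in one exhaustive acylation. The forward steps must acetylate an axial tertiary alcohol and then remove silicon without touching the acetates.

**19 ⇒ 18 ⇒ 16 (C10–CH3, then C10=O back to C10=CH2).** The axial C10 alcohol with equatorial methyl is the product of equatorial attack of a methyl nucleophile on ketone 18. Epoxidation and hydride opening would give the other epimer, so the ketone is the right precursor here. Ketone 18 comes from oxidative cleavage of the exocyclic methylene of 16.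

**16 ⇒ 15 ⇒ 14 ⇒ 13 (Si–O at C22; C15 carbinol by epoxide opening; epoxide C–O).** The equatorial C15 alcohol with axial methyl is the product of equatorial epoxidation of a C15 methylene and hydride opening at the primary carbon. In C2-symmetric diol-diene 13 the two methylenes are homotopic, so mono-epoxidation gives the single compound 14 and recovered 13 is reused. The link between "free C22–OH" and "equatorial C15 carbinol" cannot be made by a directing effect. It is made by mono-silylation of triol 15 and separation from the regioisomer. Silylation is placed after the epoxide has been reduced, so that every unwanted silylation product returns to 15 with fluoride. Silylating 13 first was rejected because the wrong regioisomer of the following epoxidation would be lost.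

**13 ⇒ 11 (O–C2, C6–C11, O–C23, C14–C19).** The four ring-forming bonds are cut at once, leading to tetraepoxide bis(allylsilane) 11. Cuts through one ring at a time would need two separate bicycle syntheses and a later sp3–sp3 union. This cut removes all four rings, inverts or retains the six epoxide stereocentres predictably and creates C11 and C14. The precursor is an acyclic C2-symmetric chain. The forward reaction must run two independent epoxonium cascades to completion on one molecule.

**11 ⇒ 10 (C12–C13).** The chain is C2-symmetric about this bond, so it is cut to two identical allylic bromides 10 and formed by reductive homocoupling. A sulfone–bromide alkylation would make the same bond in three steps and is kept as a reserve. The forward step must couple the primary termini and keep the alkene geometry.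

**10 ⇒ 8 ⇒ 7 ⇒ 6 (C–Br, ester reduction, four epoxide C–O bonds).** The bromide comes from allylic alcohol 8 and this from ester 7. The epoxides are introduced at the ester stage, on 6. Only there is the C10=C11 alkene deactivated by conjugation, so reagent-controlled Shi epoxidation touches only the C2=C3 and C6=C7 alkenes. After reduction the allylsilane alkene would compete.

**6 ⇒ 4 + 5; 4 ⇒ 3 (C10–CH2Si, C10–O).** The allylsilane is cut at the C10–CH2Si bond to (Z)-enol triflate 4 and Grignard reagent 5. The triflate geometry, fixed by chelation in β-keto ester 3, becomes the (Z)-allylsilane geometry that the chair of the key step needs.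

**3 ⇒ 1 + 2 (C8–C9).** β-Keto ester 3 is the γ-alkylation product of the dianion of methyl acetoacetate 1 with geranyl bromide 2. Geranyl bromide supplies C1–C8 with the (E)-C6=C7 alkene.

## Roads not taken

**Alternative 1:** The cut runs through both cyclohexanes (C6–C11/C7–C8 and C14–C19/C17–C18) and leads to the central tetraene A2, (3E,7E)-3,8-dimethyldeca-1,3,7,9-tetraene, and two molecules of the acrolein A3, (E)-3-benzoyloxy-2-methylacrolein. Forward, a chiral oxazaborolidinium Lewis acid would steer a double Diels–Alder reaction to the C2-symmetric dialdehyde dibenzoate A1.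
- Merits: six stereocentres, two of them quaternary, are set by catalyst control from achiral pieces in a pericyclic step, and the bridge is present from the start. In robustness of the ring-forming event this road is better than a long cationic cascade.
- Weak points: A1 contains only the carbocycles. Both oxepanes must be grown from neopentyl aldehydes, with the C3/C22 carbinols set without a nearby control element and the rings closed through tertiary ethers. The C9=C10 and C15=C16 ring alkenes must be hydrated regio- and stereoselectively. The aldehyde must end up trans to the bridge substituent at both ends.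
- Comparison: A1 is C2-symmetric like 13, so the same desymmetrisation is owed. The chosen plan sets against the safer cycloaddition that it closes the oxepanes, the C3/C22 carbinols and the ring fusions in the same step, from two Shi epoxidations.

**Alternative 2:** The cut removes C5–C6 and C11–C12 from one cyclohexane and leads to the enone A5, (S)-4-(tert-butyldimethylsilyloxy)-3-methylcyclohex-2-en-1-one. Forward, the homoprenyl Grignard reagent A6 adds under monovalent-copper catalysis with a silyl chloride anti to the C7 silyloxy group, and the regenerated enolate is alkylated by tert-butyl iodoacetate A7 to give cyclohexanone A4.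
- Merits: the stereocontrol is substrate-based and well understood, and the C10 ketone is delivered directly. The two bicycles are made separately, so the left and right halves are different from the outset and no statistical step is needed. In this respect the road is clearly better than the chosen plan.
- Weak points: a quaternary centre is made by conjugate addition to a β,β-disubstituted enone next to the silyloxy carbon, then a hindered α-carbon is alkylated trans to it. The oxepane must then close by attack of the C7 hydroxyl at tertiary C2, where the six-membered ether is a competitor. C3 needs a separate asymmetric step. All of this is done twice, followed by an sp3–sp3 union at C12–C13 next to ring stereocentres.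
- Comparison: the chosen plan has far fewer steps and relays all core stereochemistry from the epoxides. It must set the recycling loop at step 11 against the clean differentiation of this road.

**Alternative 3:** The cut is the O–C7 bond of one oxepane and leads to a ring-opened derivative of the ent-labdane andrographolide A9. Forward, the silylated C2 tertiary alcohol would add to a C7 ketone and a silane would reduce the seven-membered oxocarbenium ion under a Lewis acid, giving bicycle A8 with a C12 silyloxymethyl arm.
- Merits: the chiral pool supplies the cyclohexane with the correct absolute configuration at C6 and C11 and the exocyclic methylene at C10. Reductive etherification is dependable for the trans-fused oxepane. The halves are differentiated by construction, again better than the chosen plan.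
- Weak points: the degradation is long. The bond between the future C2 and the ring-fusion carbon (future C7), which has no functional handle, must be cleaved. The hydroxymethyl group must become methyl and the butenolide side chain must be trimmed to one carbon. By descriptor comparison the C3 carbinol of A9 appears to need inversion. Two bicycles must be made and joined at C12–C13.
- Comparison: the chosen plan relies on reagent control and a demanding cascade where this road uses nature's stereochemistry, but it reaches the tetracycle in eight steps.

Key step: step 8

Assumption: the L-fructose-derived enantiomer of the Shi ketone is taken as purchasable (it is otherwise made from L-sorbose); it should give the (S)-configured epoxides.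
Remark: metal enolates, alkoxides and carbanions generated in situ are treated as salts of the numbered compounds; covalent intermediates that are not isolated (9, 12, 17) carry their own numbers.

## Route

Step 1
Reactants: 1 methyl acetoacetate; 2 geranyl bromide
Product: 3 methyl (6E)-7,11-dimethyl-3-oxododeca-6,10-dienoate
Conditions: NaH, THF, 0 °C; n-BuLi, 0 °C; then 2, 0 °C → rt; aq. HCl
Reagents that add atoms: none
Why: Dianion alkylation of a β-keto ester: the more reactive terminal carbanion attacks the allylic bromide by SN2 at the primary carbon, forming C8–C9 with the (E)-alkene unchanged.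

Step 2
Reactants: 3 methyl (6E)-7,11-dimethyl-3-oxododeca-6,10-dienoate
Product: 4 methyl (2Z,6E)-7,11-dimethyl-3-(trifluoromethanesulfonyloxy)dodeca-2,6,10-trienoate
Conditions: Tf2O, sat. aq. LiOH, hexanes, 5 °C
Reagents that add atoms: trifluoromethanesulfonic anhydride, O=S(=O)(OS(=O)(=O)C(F)(F)F)C(F)(F)F
Why: Lithium chelation between the enolate oxygen and the ester carbonyl holds the enolate in the Z geometry and O-sulfonylation traps it as the (Z)-enol triflate; the isolated alkenes are inert in the basic two-phase medium.

Step 3
Reactants: 4 methyl (2Z,6E)-7,11-dimethyl-3-(trifluoromethanesulfonyloxy)dodeca-2,6,10-trienoate; 5 (trimethylsilyl)methylmagnesium chloride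
Product: 6 methyl (2Z,6E)-7,11-dimethyl-3-[(trimethylsilyl)methyl]dodeca-2,6,10-trienoate
Conditions: Pd(PPh3)4 (5 mol %), THF, 0 °C → rt
Reagents that add atoms: none
Why: Kumada coupling: zerovalent palladium inserts into the vinyl C–OTf bond, the silylmethyl Grignard reagent (no β-hydrogen) transmetalates and reductive elimination proceeds with retention, giving the (Z)-allylsilane; the conjugated ester is not attacked by this weakly nucleophilic Grignard reagent at 0 °C.

Step 4
Reactants: 6 methyl (2Z,6E)-7,11-dimethyl-3-[(trimethylsilyl)methyl]dodeca-2,6,10-trienoate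
Product: 7 methyl (2Z)-5-[(2S,3S)-3-{2-[(2S)-3,3-dimethyloxiran-2-yl]ethyl}-3-methyloxiran-2-yl]-3-[(trimethylsilyl)methyl]pent-2-enoate (squalene locants 3S,6S,7S)
Conditions: L-fructose-derived Shi ketone (cat.), Oxone (2KHSO5·KHSO4·K2SO4), K2CO3, Bu4NHSO4, MeCN/CH2(OMe)2/aq. Na2B4O7 buffer, 0 °C
Reagents that add atoms: potassium peroxymonosulfate (active component of Oxone), [K+].[O-]S(=O)(=O)OO
Why: Shi asymmetric epoxidation: the chiral dioxirane transfers oxygen through a spiro transition state to the two electron-rich trisubstituted alkenes, the L-fructose-derived ketone setting 3S and 6S,7S under reagent control, while the ester-conjugated C10=C11 alkene is too electron-poor to react.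

Step 5
Reactants: 7 diepoxy ester (3S,6S,7S)
Product: 8 (2Z)-5-[(2S,3S)-3-{2-[(2S)-3,3-dimethyloxiran-2-yl]ethyl}-3-methyloxiran-2-yl]-3-[(trimethylsilyl)methyl]pent-2-en-1-ol
Conditions: i-Bu2AlH, CH2Cl2, −78 °C; aq. KNaC4H4O6
Reagents that add atoms: none
Why: 1,2-Reduction of the enoate by the aluminium hydride at low temperature, where trisubstituted epoxides and the allylsilane are inert and the alkene geometry is untouched.

Step 6
Reactants: 8 diepoxy allylic alcohol
Product: 10 [(2Z)-4-bromo-2-(2-{(2S,3S)-3-[2-((2S)-3,3-dimethyloxiran-2-yl)ethyl]-3-methyloxiran-2-yl}ethyl)but-2-en-1-yl]trimethylsilane, via allylic mesylate 9 (not isolated)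
Conditions: MsCl, Et3N, CH2Cl2, −40 °C; then LiBr, THF, 0 °C
Reagents that add atoms: lithium bromide, [Li+].[Br-]
Why: Sulfonylation of the primary allylic alcohol and SN2 displacement by bromide under neutral conditions, which avoids acid that would open the epoxides or protodesilylate the allylsilane; no stereocentre is touched.

Step 7
Reactants: 10 diepoxy allylic bromide (two molecules)
Product: 11 (3S,6S,7S,10Z,14Z,18S,19S,22S)-squalene 2,3;6,7;18,19;22,23-tetraepoxide in which the methyl groups on C10 and C15 each carry a trimethylsilyl group
Conditions: CoCl(PPh3)3, benzene, rt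
Reagents that add atoms: none
Why: Reductive homocoupling of an allylic bromide by the monovalent cobalt complex: halogen abstraction gives an allyl–cobalt intermediate that couples at the less hindered primary termini (C12–C13, head-to-head) with retention of the trisubstituted alkene geometry, under neutral conditions that leave epoxides and allylsilanes alone.

Step 8
Reactants: 11 tetraepoxide bis(allylsilane)
Product: 13 1,2-bis[(3S,5aS,6R,9aS)-3-hydroxy-2,2,5a-trimethyl-7-methylidenedecahydro-1-benzoxepin-6-yl]ethane (squalene locants 3S,6S,7S,11R,14R,18S,19S,22S; exocyclic methylenes at C10 and C15), via bis(trimethylsilyl) ether 12 (not isolated)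
Conditions: Me3SiOTf (2.5 equiv), 2,6-di-tert-butyl-4-methylpyridine, CH2Cl2, −78 °C; then K2CO3, MeOH, rt
Reagents that add atoms: none
Why: Me3SiOTf silylates a terminal epoxide oxygen, the oxygen of the neighbouring 6,7- (18,19-) epoxide opens it at tertiary C2 (C23) to give a bicyclic epoxonium ion, the allylsilane carbon C11 (C14) opens this ion at tertiary C6 (C19) with inversion, and loss of silicon from the β-silyl cation leaves the exocyclic methylene and returns the silyl triflate, so 11 → 12 is a net isomerisation. The closest known reaction type is the silyl-triflate-promoted oxa-/carbacyclisation cascade of a 1,5-diepoxide terminated by an allylsilane, here run at both ends of one chain. Each oxepane closes in the endo mode at the terminal epoxide (7-endo, O–C2 and O–C23) and each cyclohexane by 6-endo attack of the alkene on the epoxonium ion (C6–C11 and C14–C19). The new stereocentres C11 and C14 are set by a chair transition state in which the (Z)-allylsilane holds the bridge chain equatorial; C6 and C19 are inverted, C3, C7, C18 and C22 are retained from the (S)-epoxides, and the trans-epoxide geometry becomes the trans ring fusion. The step needs opening at C2/C23 and C6/C19, which the tertiary-cation character of the trisubstituted epoxides secures, and initiation at the terminal epoxides, which their accessibility and the fast participation of the inner epoxide oxygen favour. The hindered pyridine removes adventitious triflic acid that would protodesilylate the allylsilanes or open epoxides unselectively. The ethylene bridge insulates the two ends, so both cascades should converge on C2-symmetric 12, which K2CO3 in methanol cleaves to diol 13.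

Step 9
Reactants: 13 tetracyclic diol-diene
Product: 14 mono-epoxide of 13: the C15 methylene is a spiro-oxirane with equatorial oxygen (3S,6S,7S,11R,14S,15S,18S,19S,22S); C10 methylene intact
Conditions: mCPBA (0.6 equiv), NaHCO3, CH2Cl2, −20 → 0 °C; unreacted 13 recovered
Reagents that add atoms: 3-chloroperbenzoic acid, OOC(=O)c1cccc(Cl)c1
Why: Prilezhaev epoxidation: the peracid approaches the exocyclic alkene from the equatorial direction, away from the syn-axial angular methyl, so the oxygen becomes equatorial; the two methylenes of 13 are homotopic, so mono-oxidation gives one compound and sub-stoichiometric oxidant limits the bis-epoxide.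

Step 10
Reactants: 14 mono-epoxide
Product: 15 triol (3S,6S,7S,11R,14S,15S,18S,19S,22S): equatorial tertiary C15–OH with axial C15 methyl, C10 methylene, free C3–OH and C22–OH
Conditions: LiAlH4, THF, 0 → 50 °C; H2O, aq. NaOH
Reagents that add atoms: none
Why: SN2 opening of the 1,1-disubstituted epoxide by hydride at the primary carbon leaves the oxygen on C15 with the configuration set in step 9; the exocyclic alkene and the ethers are inert.

Step 11
Reactants: 15 triol
Product: 16 22-O-tert-butyldimethylsilyl ether of 15 (silyl ether in the half that carries the C15 carbinol; C3–OH and C15–OH free)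
Conditions: TBSCl (1 equiv), imidazole, DMF, rt; chromatographic separation; the other silylation products returned to 15 with Bu4NF, THF
Reagents that add atoms: tert-butyldimethylsilyl chloride, CC(C)(C)[Si](C)(C)Cl
Why: Silylation of a secondary alcohol with the silyl chloride and imidazole, to which the tertiary C15–OH is inert; the C3 and C22 hydroxyls react at like rates, so 16 must be separated from its C3 regioisomer and the bis-ether, all of which regenerate 15 on desilylation.

Step 12
Reactants: 16 mono-silyl ether
Product: 18 C10 ketone (3S,6S,7S,11S,14S,15S,18S,19S,22S) with C3–OH, C15–OH and 22-OTBS, via secondary ozonide 17 (not isolated)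
Conditions: O3, CH2Cl2, −78 °C; then PPh3, −78 °C → rt
Reagents that add atoms: ozone, [O-][O+]=O
Why: Ozonolysis of the 1,1-disubstituted alkene (cycloaddition, cycloreversion and recombination to the ozonide, then phosphine reduction); alcohols, ethers and the silyl ether tolerate ozone at −78 °C, and C11 already holds its bridge substituent in the stable equatorial position next to the new ketone.

Step 13
Reactants: 18 ketone
Product: 19 triol (3S,6S,7S,10R,11S,14S,15S,18S,19S,22S): axial tertiary C10–OH with equatorial methyl, equatorial C15–OH, C3–OH, 22-OTBS
Conditions: MeMgBr, CeCl3, THF, −78 → 0 °C; H2O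
Reagents that add atoms: methylmagnesium bromide, C[Mg]Br
Why: 1,2-Addition of the methyl organometallic, with CeCl3 suppressing enolisation; attack from the equatorial side, opposite the syn-axial C6 methyl, gives the axial alcohol with equatorial methyl (10R).

Step 14
Reactants: 19 triol
Product: 20 3,10,15-triacetate 22-O-tert-butyldimethylsilyl ether
Conditions: Ac2O, DMAP, Et3N, CH2Cl2, rt → 40 °C
Reagents that add atoms: acetic anhydride, CC(=O)OC(C)=O
Why: DMAP-catalysed acylation through the N-acetylpyridinium ion: the secondary C3–OH reacts fast, the equatorial C15–OH and the axial C10–OH more slowly under excess anhydride and gentle warming, and the silyl ether keeps C22 out of the reaction.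

Step 15
Reactants: 20 triacetate silyl ether
Product: 21 target, (3S,6S,7S,10R,11S,14S,15S,18S,19S,22S)-3,10,15-triacetate with free C22–OH
Conditions: HF·pyridine, pyridine/THF, 0 °C → rt
Reagents that add atoms: none
Why: Fluoride-driven Si–O cleavage in a buffered medium that leaves secondary and tertiary acetates and the tertiary ethers untouched; no acyl migration is possible because no acetate is near C22.

## Compound list

1 | methyl acetoacetate | COC(=O)CC(C)=O | starting material
2 | geranyl bromide | CC(C)=CCC/C(C)=C/CBr | starting material
3 | methyl (6E)-7,11-dimethyl-3-oxododeca-6,10-dienoate | CC(C)=CCC/C(C)=C/CCC(=O)CC(=O)OC | intermediate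
4 | methyl (2Z,6E)-7,11-dimethyl-3-(trifluoromethanesulfonyloxy)dodeca-2,6,10-trienoate | CC(C)=CCC/C(C)=C/CC/C(OS(=O)(=O)C(F)(F)F)=C/C(=O)OC | intermediate
5 | (trimethylsilyl)methylmagnesium chloride | C[Si](C)(C)C[Mg]Cl | starting material
6 | methyl (2Z,6E)-7,11-dimethyl-3-[(trimethylsilyl)methyl]dodeca-2,6,10-trienoate | CC(C)=CCC/C(C)=C/CC/C(C[Si](C)(C)C)=C/C(=O)OC | intermediate
7 | methyl (2Z)-5-[(2S,3S)-3-{2-[(2S)-3,3-dimethyloxiran-2-yl]ethyl}-3-methyloxiran-2-yl]-3-[(trimethylsilyl)methyl]pent-2-enoate | CC1(C)O[C@H]1CC[C@]2(C)O[C@H]2CC/C(C[Si](C)(C)C)=C/C(=O)OC | intermediate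
8 | (2Z)-5-[(2S,3S)-3-{2-[(2S)-3,3-dimethyloxiran-2-yl]ethyl}-3-methyloxiran-2-yl]-3-[(trimethylsilyl)methyl]pent-2-en-1-ol | CC1(C)O[C@H]1CC[C@]2(C)O[C@H]2CC/C(C[Si](C)(C)C)=C/CO | intermediate
9 | methanesulfonate of 8 | CC1(C)O[C@H]1CC[C@]2(C)O[C@H]2CC/C(C[Si](C)(C)C)=C/COS(C)(=O)=O | intermediate
10 | [(2Z)-4-bromo-2-(2-{(2S,3S)-3-[2-((2S)-3,3-dimethyloxiran-2-yl)ethyl]-3-methyloxiran-2-yl}ethyl)but-2-en-1-yl]trimethylsilane | CC1(C)O[C@H]1CC[C@]2(C)O[C@H]2CC/C(C[Si](C)(C)C)=C/CBr | intermediate
11 | (3S,6S,7S,10Z,14Z,18S,19S,22S)-squalene 2,3;6,7;18,19;22,23-tetraepoxide with trimethylsilyl groups on the C10 and C15 methyl carbons | CC1(C)O[C@H]1CC[C@]2(C)O[C@H]2CC/C(C[Si](C)(C)C)=C/CC/C=C(C[Si](C)(C)C)/CC[C@@H]3O[C@@]3(C)CC[C@@H]4OC4(C)C | intermediate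
12 | 3,22-bis(trimethylsilyl) ether of 13 | C[Si](C)(C)O[C@H]1CC[C@]2(C)[C@H](CCC(=C)[C@H]2CC[C@H]2[C@]3(C)CC[C@H](O[Si](C)(C)C)C(C)(C)O[C@H]3CCC2=C)OC1(C)C | intermediate
13 | 1,2-bis[(3S,5aS,6R,9aS)-3-hydroxy-2,2,5a-trimethyl-7-methylidenedecahydro-1-benzoxepin-6-yl]ethane | O[C@H]1CC[C@]2(C)[C@H](CCC(=C)[C@H]2CC[C@H]2[C@]3(C)CC[C@H](O)C(C)(C)O[C@H]3CCC2=C)OC1(C)C | intermediate
14 | mono-epoxide of 13 (15S spiro-oxirane, oxygen equatorial; 3S,6S,7S,11R,14S,18S,19S,22S) | O[C@H]1CC[C@]2(C)[C@H](CCC(=C)[C@H]2CC[C@H]2[C@]3(C)CC[C@H](O)C(C)(C)O[C@H]3CC[C@@]24CO4)OC1(C)C | intermediate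
15 | 3,15,22-triol with C10 methylene (3S,6S,7S,11R,14S,15S,18S,19S,22S) | O[C@H]1CC[C@]2(C)[C@H](CCC(=C)[C@H]2CC[C@H]2[C@]3(C)CC[C@H](O)C(C)(C)O[C@H]3CC[C@]2(C)O)OC1(C)C | intermediate
16 | 22-O-tert-butyldimethylsilyl ether of 15 | O[C@H]1CC[C@]2(C)[C@H](CCC(=C)[C@H]2CC[C@H]2[C@]3(C)CC[C@H](O[Si](C)(C)C(C)(C)C)C(C)(C)O[C@H]3CC[C@]2(C)O)OC1(C)C | intermediate
17 | secondary ozonide of 16 (spiro-1,2,4-trioxolane at C10, epimer mixture at that carbon) | O[C@H]1CC[C@]2(C)[C@H](CCC4(OCOO4)[C@H]2CC[C@H]2[C@]3(C)CC[C@H](O[Si](C)(C)C(C)(C)C)C(C)(C)O[C@H]3CC[C@]2(C)O)OC1(C)C | intermediate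
18 | C10 ketone with C3–OH, C15–OH and 22-OTBS (3S,6S,7S,11S,14S,15S,18S,19S,22S) | O[C@H]1CC[C@]2(C)[C@H](CCC(=O)[C@H]2CC[C@H]2[C@]3(C)CC[C@H](O[Si](C)(C)C(C)(C)C)C(C)(C)O[C@H]3CC[C@]2(C)O)OC1(C)C | intermediate
19 | 3,10,15-triol 22-O-tert-butyldimethylsilyl ether (3S,6S,7S,10R,11S,14S,15S,18S,19S,22S) | O[C@H]1CC[C@]2(C)[C@H](CC[C@@](C)(O)[C@H]2CC[C@H]2[C@]3(C)CC[C@H](O[Si](C)(C)C(C)(C)C)C(C)(C)O[C@H]3CC[C@]2(C)O)OC1(C)C | intermediate
20 | 3,10,15-triacetate 22-O-tert-butyldimethylsilyl ether | CC(=O)O[C@H]1CC[C@]2(C)[C@H](CC[C@@](C)(OC(C)=O)[C@H]2CC[C@H]2[C@]3(C)CC[C@H](O[Si](C)(C)C(C)(C)C)C(C)(C)O[C@H]3CC[C@]2(C)OC(C)=O)OC1(C)C | intermediate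
21 | CNP0169816.1: (3S,6S,7S,10R,11S,14S,15S,18S,19S,22S)-3,10,15-triacetate with free C22–OH | CC(=O)O[C@H]1CC[C@]2(C)[C@H](CC[C@@](C)(OC(C)=O)[C@H]2CC[C@H]2[C@]3(C)CC[C@H](O)C(C)(C)O[C@H]3CC[C@]2(C)OC(C)=O)OC1(C)C | target

## Step count and risks

Total step count: 15. Longest linear sequence: 15 steps, from 1 and 2 to 21; step 7 uses bromide 10 twice.

**Step 8 (key step).** Two independent cascades must both finish on one molecule, so every loss is counted twice. The likely failures are:
- one end stalling after the other has cyclised;
- silylation of an inner epoxide first, giving carbocyclisation without oxepane formation;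
- exo opening to five- or six-membered ethers;
- protodesilylation of an allylsilane by traces of triflic acid.

Fallback, cascade before union: the route leaves at alcohol 8 and returns at 13. Silylation with tert-butylchlorodiphenylsilane and imidazole gives the tert-butyldiphenylsilyl ether F1. A single cascade under the conditions of step 8 gives the bicyclic bis(silyl ether) F2, which is not isolated, and Bu4NF gives the bicyclic diol F3. Iodine, PPh3 and imidazole convert only the unhindered primary hydroxyl into the primary iodide F4. Nickel-catalysed reductive homocoupling of this alkyl iodide (NiCl2(dme), a terpyridine ligand, Mn powder, DMF) forms C12–C13 and gives 13.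

**Step 7.** The allyl intermediate may couple through its tertiary terminus (head-to-tail), lose alkene geometry, or undergo desilylative 1,4-elimination to a diene.

Fallback, sulfone alkylation: the route leaves at bromide 10 and returns at 11. Sodium benzenesulfinate in DMF gives the allylic phenyl sulfone F5. Its lithium carbanion (n-BuLi, THF, −78 °C) is alkylated by a second equivalent of 10 to give the C12-phenylsulfonyl chain F6. Reductive desulfonylation with PdCl2(dppp) and LiBHEt3 at 0 °C, with hydride delivered to the less substituted allyl terminus, gives 11.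

**Step 11.** The two secondary hydroxyls are remote from everything that distinguishes the halves, so silylation is regiorandom. On statistical grounds no more than about a quarter of 15 can emerge as 16 in one pass, and the regioisomers may not separate cleanly.

Fallback, differentiation deferred to the last step: the route leaves at 15 and returns at 21. Ozonolysis of 15, through the ozonide F7 and reduction with PPh3, gives the keto-triol F8. MeMgBr with CeCl3 gives the tetraol F9. Exhaustive acetylation gives the tetraacetate F10. Partial methanolysis with K2CO3 in MeOH, which spares the tertiary acetates, removes one secondary acetate. Target 21 is separated from its C3-hydroxy regioisomer by HPLC, and the other fractions are re-acetylated to F10.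

**Step 9.** Facial selectivity of the peracid may be incomplete, because the equatorial approach is flanked by the bridge substituent, and over-oxidation to the bis-epoxide consumes material.

Fallback, radical hydration: the route leaves at 13 and returns at 15, bypassing 14. Mukaiyama hydration of one methylene (Co(acac)2, PhSiH3, O2, i-PrOH, limited conversion) forms a tertiary C15 radical. Oxygen should trap it on the equatorial face, away from the syn-axial methyl, giving 15 directly.

**Step 14.** Acylation of the axial C10 hydroxyl, which is syn-axial to the C6 methyl, may stop short. Forcing conditions risk elimination of the tertiary carbinols or loss of the silyl ether.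

Fallback, acylation of the alkoxides as they form: the route leaves at ketone 18 and returns at 20. After the methyl addition of step 13 the magnesium alkoxides at C3, C10 and C15 are not protonated but quenched in the same flask with excess Ac2O. The tertiary acetates are then made from the more nucleophilic alkoxides and 19 is never isolated.

## Further compounds

F1 | step 8 | tert-butyldiphenylsilyl ether of 8 | CC1(C)O[C@H]1CC[C@]2(C)O[C@H]2CC/C(C[Si](C)(C)C)=C/CO[Si](c3ccccc3)(c3ccccc3)C(C)(C)C
F2 | step 8 | bicyclic bis(silyl ether): 3-trimethylsilyloxy oxepane–cyclohexane with C10 methylene and C12 tert-butyldiphenylsilyloxy group | C[Si](C)(C)O[C@H]1CC[C@]2(C)[C@H](CCC(=C)[C@H]2CO[Si](c3ccccc3)(c3ccccc3)C(C)(C)C)OC1(C)C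
F3 | step 8 | bicyclic diol: (3S,5aS,6R,9aS)-6-(hydroxymethyl)-2,2,5a-trimethyl-7-methylidenedecahydro-1-benzoxepin-3-ol | O[C@H]1CC[C@]2(C)[C@H](CCC(=C)[C@H]2CO)OC1(C)C
F4 | step 8 | bicyclic primary iodide: 6-(iodomethyl) analogue of F3 | O[C@H]1CC[C@]2(C)[C@H](CCC(=C)[C@H]2CI)OC1(C)C
F5 | step 7 | allylic phenyl sulfone from 10 | CC1(C)O[C@H]1CC[C@]2(C)O[C@H]2CC/C(C[Si](C)(C)C)=C/CS(=O)(=O)c3ccccc3
F6 | step 7 | 12-phenylsulfonyl derivative of 11 (epimer mixture at C12) | CC1(C)O[C@H]1CC[C@]2(C)O[C@H]2CC/C(C[Si](C)(C)C)=C/C(S(=O)(=O)c5ccccc5)C/C=C(C[Si](C)(C)C)/CC[C@@H]3O[C@@]3(C)CC[C@@H]4OC4(C)C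
F7 | step 11 | secondary ozonide of 15 (epimer mixture at C10) | O[C@H]1CC[C@]2(C)[C@H](CCC4(OCOO4)[C@H]2CC[C@H]2[C@]3(C)CC[C@H](O)C(C)(C)O[C@H]3CC[C@]2(C)O)OC1(C)C
F8 | step 11 | C10 ketone 3,15,22-triol | O[C@H]1CC[C@]2(C)[C@H](CCC(=O)[C@H]2CC[C@H]2[C@]3(C)CC[C@H](O)C(C)(C)O[C@H]3CC[C@]2(C)O)OC1(C)C
F9 | step 11 | 3,10,15,22-tetraol (10R,15S) | O[C@H]1CC[C@]2(C)[C@H](CC[C@@](C)(O)[C@H]2CC[C@H]2[C@]3(C)CC[C@H](O)C(C)(C)O[C@H]3CC[C@]2(C)O)OC1(C)C
F10 | step 11 | 3,10,15,22-tetraacetate | CC(=O)O[C@H]1CC[C@]2(C)[C@H](CC[C@@](C)(OC(C)=O)[C@H]2CC[C@H]2[C@]3(C)CC[C@H](OC(C)=O)C(C)(C)O[C@H]3CC[C@]2(C)OC(C)=O)OC1(C)C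
F0 | step 9 | none | none
F0 | step 14 | none | none
A1 | alternative 1 | C2-symmetric bis(cyclohexene) dialdehyde dibenzoate | O=C[C@]1(C)[C@@H](OC(=O)c2ccccc2)CC=C(C)[C@H]1CC[C@@H]1C(C)=CC[C@H](OC(=O)c3ccccc3)[C@@]1(C)C=O
A2 | alternative 1 | (3E,7E)-3,8-dimethyldeca-1,3,7,9-tetraene | C=C/C(C)=C/CC/C=C(C)/C=C
A3 | alternative 1 | (E)-3-benzoyloxy-2-methylacrolein | O=C/C(C)=C/OC(=O)c1ccccc1
A4 | alternative 2 | cyclohexanone with C6 quaternary centre, homoprenyl chain and C11 tert-butyl acetate arm | O=C1CC[C@H](O[Si](C)(C)C(C)(C)C)[C@@](C)(CCC=C(C)C)[C@@H]1CC(=O)OC(C)(C)C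
A5 | alternative 2 | (S)-4-(tert-butyldimethylsilyloxy)-3-methylcyclohex-2-en-1-one | O=C1CC[C@H](O[Si](C)(C)C(C)(C)C)C(C)=C1
A6 | alternative 2 | 4-methylpent-3-enylmagnesium bromide | CC(C)=CCC[Mg]Br
A7 | alternative 2 | tert-butyl iodoacetate | CC(C)(C)OC(=O)CI
A8 | alternative 3 | left oxepane–cyclohexane bicycle with C12 tert-butyldiphenylsilyloxymethyl arm | CC(=O)O[C@H]1CC[C@]2(C)[C@H](CC[C@@](C)(OC(C)=O)[C@H]2CO[Si](c3ccccc3)(c3ccccc3)C(C)(C)C)OC1(C)C
A9 | alternative 3 | andrographolide | C[C@@]12CC[C@H]([C@@]([C@H]1CCC(=C)[C@H]2C/C=C/3\[C@@H](COC3=O)O)(C)CO)O
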